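Target **18** ⇐ **15** by dehydration of the C8 tertiary alcohol to the 8(17)-methylene and loss of the O15 silyl group; **15** ⇐ **13** by SN2 acetate inversion at C14.
**13** ⇐ **10**: the C13–C14 bond and both side-chain stereocentres come from an Ireland–Claisen [3,3] rearrangement of glycolate ester **7**, with chirality transfer from C11.
**7** ⇐ (11R,12E)-allylic alcohol **6** ⇐ (+)-sclareolide **1** by α-face enolate hydroxylation at C11, lactone-to-lactol reduction and (E)-ethylidenation.
Rings: none is formed; the trans-decalin (rings A and B, with C5, C9, C10 and the C8 oxygen) is bought in **1**, and only its lactone ring is opened.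

Assumption: labdane numbering is used (C8 = ring carbinol/olefin carbon, C9 carries the side chain C11–C16, C17 on C8, C20 on C10); α is the face opposite the C10 methyl.

**Route**

Step 1
Reactants: 1 (+)-sclareolide
Product: 4 (11S)-11α-hydroxysclareolide, via potassium lactone enolate 2 (not isolated), via potassium 11α-peroxide 3 (not isolated)
Conditions: KN(SiMe3)2, THF, −78 °C; O2, P(OEt)3, −78 °C; AcOH quench
Reagents that add atoms: dioxygen, O=O; KN(SiMe3)2, C[Si](C)(C)[N-][Si](C)(C)C.[K+] (potassium stays only in 2 and 3)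
Why: Enolate oxygenation (α-hydroxylation of a lactone) in which O2 attacks the enolate on the α-face, anti to the axial C8 and C10 methyls, and the phosphite reduces the peroxide in situ, so the bought ring stereocentres set C11.

Step 2
Reactants: 4 (11S)-11α-hydroxysclareolide
Product: 5 (11S)-11-hydroxysclareolide lactol (anomer mixture at C12)
Conditions: i-Bu2AlH (2.3 equiv), CH2Cl2, −78 °C
Reagents that add atoms: none
Why: Partial reduction of a γ-lactone with i-Bu2AlH stops at the aluminium hemiacetal at −78 °C (one equivalent is spent on the free hydroxyl), and C11 is untouched.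

Step 3
Reactants: 5 (11S)-11-hydroxysclareolide lactol
Product: 6 (11R,12E)-14,15-dinorlabd-12-ene-8α,11-diol
Conditions: CrCl2 (8 equiv), CH3CHI2, THF, rt
Reagents that add atoms: 1,1-diiodoethane, CC(I)I
Why: Takai–Utimoto alkylidenation, in which the geminal dichromium reagent adds to the open hydroxy-aldehyde form of the lactol and eliminates to the (E)-alkene (typically ≥9:1) while tolerating free hydroxyls; C11 keeps its geometry and becomes R only because the CIP priorities change.

Step 4
Reactants: 6 (11R,12E)-14,15-dinorlabd-12-ene-8α,11-diol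
Product: 7 (11R,12E)-8α-hydroxy-14,15-dinorlabd-12-en-11-yl (benzyloxy)acetate
Conditions: BnOCH2COCl, pyridine, DMAP (cat.), CH2Cl2, 0 °C → rt
Reagents that add atoms: (benzyloxy)acetyl chloride, O=C(Cl)COCc1ccccc1
Why: DMAP-catalysed acylation takes the secondary allylic hydroxyl only, because the tertiary C8 hydroxyl is too hindered to acylate.

Step 5
Reactants: 7 (11R,12E)-8α-hydroxy-14,15-dinorlabd-12-en-11-yl (benzyloxy)acetate
Product: 10 (11E,13R,14S)-14-benzyloxy-8α-hydroxylabd-11-en-15-oic acid, via bis-TMS (Z)-ketene acetal 8 (not isolated), via bis-TMS rearranged ester 9 (not isolated)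
Conditions: LiN(SiMe3)2 (3 equiv), TMSCl–Et3N, THF, −78 °C → rt; then 1 M HCl
Reagents that add atoms: chlorotrimethylsilane, C[Si](C)(C)Cl (silicon stays only in 8 and 9)
Why: Ireland–Claisen [3,3]-sigmatropic rearrangement in which lithium chelation gives the (Z)-ketene acetal and a chair transition state with the decalin equatorial forms the C13–C14 bond, transferring the C11 configuration to C13 (R) and C14 (S, syn) and leaving an (E)-C11=C12 alkene.

Step 6
Reactants: 10 (11E,13R,14S)-14-benzyloxy-8α-hydroxylabd-11-en-15-oic acid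
Product: 11 (11E,13R,14S)-14-benzyloxylabd-11-ene-8α,15-diol
Conditions: LiAlH4, THF, 0 °C → 50 °C
Reagents that add atoms: none
Why: Hydride reduction of the carboxylic acid to the primary alcohol leaves the benzyl ether, the alkene and the tertiary alcohol untouched.

Step 7
Reactants: 11 (11E,13R,14S)-14-benzyloxylabd-11-ene-8α,15-diol
Product: 12 (11E,13R,14S)-14-benzyloxy-15-(triethylsilyloxy)labd-11-en-8α-ol
Conditions: TESCl (1.1 equiv), imidazole, CH2Cl2, −20 → 0 °C
Reagents that add atoms: chlorotriethylsilane, CC[Si](Cl)(CC)CC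
Why: Silylation is selective for the primary hydroxyl because the tertiary C8 hydroxyl does not react with TESCl/imidazole.

Step 8
Reactants: 12 (11E,13R,14S)-14-benzyloxy-15-(triethylsilyloxy)labd-11-en-8α-ol
Product: 13 (13R,14S)-15-(triethylsilyloxy)labdane-8α,14-diol
Conditions: H2 (4 atm), 10% Pd/C, EtOAc, rt
Reagents that add atoms: none
Why: Catalytic hydrogenation saturates C11=C12 and hydrogenolyses the benzyl ether in one operation, done before the exocyclic alkene exists and under hydrogen-rich conditions to suppress double-bond migration toward C9 or C13.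

Step 9
Reactants: 13 (13R,14S)-15-(triethylsilyloxy)labdane-8α,14-diol
Product: 15 (13R,14R)-8α-hydroxy-15-(triethylsilyloxy)labdan-14-yl acetate, via C14 oxyphosphonium acetate 14 (not isolated)
Conditions: PPh3, DIAD, AcOH, toluene, 0 °C → rt
Reagents that add atoms: acetic acid, CC(=O)O; triphenylphosphine, c1ccc(cc1)P(c1ccccc1)c1ccccc1 (phosphorus stays only in 14)
Why: Mitsunobu reaction in which acetate displaces the oxyphosphonium by SN2, inverting C14 from S to R and installing the acetate directly, while the tertiary hydroxyl cannot react.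

Step 10
Reactants: 15 (13R,14R)-8α-hydroxy-15-(triethylsilyloxy)labdan-14-yl acetate
Product: 18 (13R,14R)-15-hydroxylabd-8(17)-en-14-yl acetate (target), via C8 chlorosulfite 16 (not isolated), via target 15-O-TES ether 17 (not isolated)
Conditions: SOCl2, pyridine, CH2Cl2, −78 °C; then AcOH–THF–H2O (3:1:1), rt
Reagents that add atoms: thionyl chloride, O=S(Cl)Cl (stays only in 16)
Why: E2 dehydration of the chlorosulfite gives the exocyclic 8(17)-alkene because the equatorial C8–O bond has no antiperiplanar ring hydrogen and only a C17 hydrogen can be removed, and dilute acid then cleaves the primary TES ether without acetyl migration.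

**Compound list**

1 | (+)-sclareolide | C[C@@]12CC[C@H]3C(C)(C)CCC[C@]3(C)[C@H]1CC(=O)O2 | starting material
2 | potassium enolate of sclareolide (not isolated) | C[C@@]12CC[C@H]3C(C)(C)CCC[C@]3(C)[C@H]1C=C([O-])O2.[K+] | intermediate
3 | potassium 11α-peroxide of sclareolide (not isolated) | C[C@@]12CC[C@H]3C(C)(C)CCC[C@]3(C)[C@H]1[C@H](O[O-])C(=O)O2.[K+] | intermediate
4 | (11S)-11α-hydroxysclareolide | C[C@@]12CC[C@H]3C(C)(C)CCC[C@]3(C)[C@H]1[C@H](O)C(=O)O2 | intermediate
5 | (11S)-11-hydroxysclareolide lactol (anomer mixture at C12) | C[C@@]12CC[C@H]3C(C)(C)CCC[C@]3(C)[C@H]1[C@H](O)C(O)O2 | intermediate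
6 | (11R,12E)-14,15-dinorlabd-12-ene-8α,11-diol | C[C@@]1(O)CC[C@H]2C(C)(C)CCC[C@]2(C)[C@H]1[C@H](O)/C=C/C | intermediate
7 | (11R,12E)-8α-hydroxy-14,15-dinorlabd-12-en-11-yl (benzyloxy)acetate | C[C@@]1(O)CC[C@H]2C(C)(C)CCC[C@]2(C)[C@H]1[C@H](OC(=O)COCc3ccccc3)/C=C/C | intermediate
8 | bis-TMS (Z)-ketene acetal of 7, 8-O-TMS (not isolated) | C[C@@]1(O[Si](C)(C)C)CC[C@H]2C(C)(C)CCC[C@]2(C)[C@H]1[C@H](O/C(O[Si](C)(C)C)=C/OCc3ccccc3)/C=C/C | intermediate
9 | trimethylsilyl (11E,13R,14S)-14-benzyloxy-8α-(trimethylsilyloxy)labd-11-en-15-oate (not isolated) | C[C@@]1(O[Si](C)(C)C)CC[C@H]2C(C)(C)CCC[C@]2(C)[C@H]1/C=C/[C@@H](C)[C@H](OCc3ccccc3)C(=O)O[Si](C)(C)C | intermediate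
10 | (11E,13R,14S)-14-benzyloxy-8α-hydroxylabd-11-en-15-oic acid | C[C@@]1(O)CC[C@H]2C(C)(C)CCC[C@]2(C)[C@H]1/C=C/[C@@H](C)[C@H](OCc3ccccc3)C(=O)O | intermediate
11 | (11E,13R,14S)-14-benzyloxylabd-11-ene-8α,15-diol | C[C@@]1(O)CC[C@H]2C(C)(C)CCC[C@]2(C)[C@H]1/C=C/[C@@H](C)[C@H](OCc3ccccc3)CO | intermediate
12 | (11E,13R,14S)-14-benzyloxy-15-(triethylsilyloxy)labd-11-en-8α-ol | C[C@@]1(O)CC[C@H]2C(C)(C)CCC[C@]2(C)[C@H]1/C=C/[C@@H](C)[C@H](OCc3ccccc3)CO[Si](CC)(CC)CC | intermediate
13 | (13R,14S)-15-(triethylsilyloxy)labdane-8α,14-diol | C[C@@]1(O)CC[C@H]2C(C)(C)CCC[C@]2(C)[C@H]1CC[C@@H](C)[C@H](O)CO[Si](CC)(CC)CC | intermediate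
14 | C14 oxyphosphonium acetate of 13 (not isolated) | C[C@@]1(O)CC[C@H]2C(C)(C)CCC[C@]2(C)[C@H]1CC[C@@H](C)[C@H](O[P+](c3ccccc3)(c3ccccc3)c3ccccc3)CO[Si](CC)(CC)CC.CC(=O)[O-] | intermediate
15 | (13R,14R)-8α-hydroxy-15-(triethylsilyloxy)labdan-14-yl acetate | C[C@@]1(O)CC[C@H]2C(C)(C)CCC[C@]2(C)[C@H]1CC[C@@H](C)[C@@H](OC(C)=O)CO[Si](CC)(CC)CC | intermediate
16 | C8 chlorosulfite of 15 (not isolated) | C[C@@]1(OS(=O)Cl)CC[C@H]2C(C)(C)CCC[C@]2(C)[C@H]1CC[C@@H](C)[C@@H](OC(C)=O)CO[Si](CC)(CC)CC | intermediate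
17 | (13R,14R)-15-(triethylsilyloxy)labd-8(17)-en-14-yl acetate (not isolated) | C=C1CC[C@H]2C(C)(C)CCC[C@]2(C)[C@H]1CC[C@@H](C)[C@@H](OC(C)=O)CO[Si](CC)(CC)CC | intermediate
18 | (13R,14R)-15-hydroxylabd-8(17)-en-14-yl acetate (CNP0285908.2) | C=C1CC[C@H]2C(C)(C)CCC[C@]2(C)[C@H]1CC[C@@H](C)[C@H](CO)OC(C)=O | target

**Step count and risks**

Total step count: 10. Longest linear sequence: 10 (fully linear, 1 → 18; step 10 is a two-stage one-pot operation).

Step 3 is the most likely to fail. Takai–Utimoto ethylidenation is well established for aldehydes but less so for an unprotected α-hydroxy lactol, and any (Z)-isomer would invert C13 in step 5. The fallback sets out from 5, which is homologated with dimethyl (1-diazo-2-oxopropyl)phosphonate, K2CO3 and MeOH to the terminal alkyne (11S)-14,15,16-trinorlabd-12-yne-8α,11-diol F3. Its lithium acetylide (n-BuLi, 3.2 equiv, then MeI) is C-methylated to (11S)-14,15-dinorlabd-12-yne-8α,11-diol F4. Trans-hydroalumination of this propargylic alcohol with NaAlH2(OCH2CH2OMe)2 gives only the (E)-allylic alcohol, and the route is rejoined at 6.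

Step 9 is next. The Mitsunobu inversion takes place at a β-branched secondary carbinol, where elimination or incomplete inversion can compete, and acetic acid is a mediocre Mitsunobu nucleophile. The fallback sets out from 13, which MsCl and Et3N convert into (13R,14S)-8α-hydroxy-15-(triethylsilyloxy)labdan-14-yl methanesulfonate F5 (the tertiary hydroxyl does not react). Displacement with CsOAc and 18-crown-6 in toluene at 90 °C is a stereospecific SN2 inversion that comes back to the route at 15.

Step 1 is the third. Oxygenation of the enolate with O2 can over-oxidise, and its face selectivity fixes C11, which in turn programmes C13 and C14. The α-face outcome is argued from sterics and was not checked against a reported result. The fallback sets out from 1, which i-Bu2AlH reduces to sclareolide lactol F1. Dehydration (MsCl, Et3N, then warming) gives the cyclic enol ether 8α,12-epoxy-13,14,15,16-tetranorlabd-11-ene F2. Dimethyldioxirane in wet acetone epoxidises F2 anti to the two axial methyls, and hydrolysis of the glycal-type epoxide in the same flask gives the α-hydroxy lactol, so the route is rejoined at 5.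

**Further compounds**

F1 | step 1 | sclareolide lactol (8α,12-epoxy-13,14,15,16-tetranorlabdan-12-ol, anomer mixture) | C[C@@]12CC[C@H]3C(C)(C)CCC[C@]3(C)[C@H]1CC(O)O2
F2 | step 1 | 8α,12-epoxy-13,14,15,16-tetranorlabd-11-ene | C[C@@]12CC[C@H]3C(C)(C)CCC[C@]3(C)[C@H]1C=CO2
F3 | step 3 | (11S)-14,15,16-trinorlabd-12-yne-8α,11-diol | C[C@@]1(O)CC[C@H]2C(C)(C)CCC[C@]2(C)[C@H]1[C@H](O)C#C
F4 | step 3 | (11S)-14,15-dinorlabd-12-yne-8α,11-diol | C[C@@]1(O)CC[C@H]2C(C)(C)CCC[C@]2(C)[C@H]1[C@H](O)C#CC
F5 | step 9 | (13R,14S)-8α-hydroxy-15-(triethylsilyloxy)labdan-14-yl methanesulfonate | C[C@@]1(O)CC[C@H]2C(C)(C)CCC[C@]2(C)[C@H]1CC[C@@H](C)[C@H](OS(C)(=O)=O)CO[Si](CC)(CC)CC
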